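Beta lost more D than delta between 2.00 h and 5.00 h, 11 percentage points of its charge against 6.7 points, and my quick number for you starts there. In concentration the two runs agree, 0.00495 M h⁻¹ for beta and 0.00491 M h⁻¹ for delta. I call the beta figure the drain, w: the D, crystals E counted, lost per litre each hour, a zero-order loss.

| flask | Z | remark | time |
|---|---|---|---|
| beta | 0.14 M | run made earlier |  |
| delta | 0.22 M | run made earlier |  |
| flask | 0.10 M |  | 6.0 h |

- beta (time / h: D / %, Q / %): 0.667: 56.9, 32.3; 1.33: 58.2, 36.2; 2.00: 55.3, 38.7; 3.00: 51.9, 42.0; 4.00: 48.7, 45.1; 5.00: 44.7, 48.3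
- delta (time / h: D / %, Q / %): 0.250: 41.6, 22.3; 0.667: 58.6, 32.2; 1.33: 60.8, 35.3; 2.00: 58.5, 36.3; 3.00: 56.7, 37.7; 4.00: 55.1, 40.1; 5.00: 51.8, 42.3

(each reading ± 0.5 percentage points)

- ratio of D to Q at 40 s
- ratio of D to Q at 15 min
- ratio of D to Q at 6.0 h

- what is said of D includes E
- E is a solid; its amount is given per volume of the solution
- what may be going on: Z <-> D; Z <-> Q; Z <-> X; E <-> D

Beta's line runs back to 62.4% of D at the start. In the flask, w takes a larger share of the charge than in beta, 29.7% over 6.0 h, which leaves D at 32.7%. With D and Q summing to 93.0%, as in beta's last reading, my ratio at 6.0 h was 0.542. The risk is that the flask's D tops out near the lowest level beta read on that line, 0.0626 M.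

The forecast, holding that “crystals E are holding dissolved D at saturation”, gave 1.92, 1.86 and 0.6, the last (0.47 to 0.73) above mine.

The flask gave 2.15, 1.83 and 0.543.

    Z ⇌ D (K = 0.730, k = 8.80 × 10⁻⁴ s⁻¹)
    Z ⇌ Q (K = 200, k = 4.00 × 10⁻⁴ s⁻¹)
    Z ⇌ X (K = 240, k = 3.40 × 10⁻⁵ s⁻¹)
    E ⇌ D, rate k4*(cs4 - [D]) while solid is left; crystals form when [D] > cs4 (solubility = 3.80 mM, k = 0.0100 s⁻¹)

Between 3.00 h and 6.00 h the flask lost 0.00500 M h⁻¹ of D, and E still stood at 28.5%. On the neighbouring flask, charged with 0.17 M of Z, w takes 17.5% over the same time, which leaves D at 44.9% and a ratio of 0.933. That neighbour held D at 45.8% and Q at 48.0%, a ratio of 0.954.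

The earlier runs and the new flask are simulated on assumed constants; the scatter is artificial.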